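**Plan**

Numbering: chain C1 (ethyl CH3) to C13, C3a is the CH2OH carbon on C3; ring C1′ (C=O), C2′=C3′, C4′ (C(CH3)OH), C5′ (quaternary, bonded to C13), C6′ (CH–ethyl).
Enabling feature: C3 carries the ethyl group C1–C2 and C3a beside the C4 carbinol, so C3a is the only primary carbon γ to O4 and sits where a five-membered 1,2-oxasilolane (O4, Si, C3a, C3, C4) can close on one of its C–H bonds.
Cuts: C3a–O (C–H silylation, then Tamao–Fleming), C4–C5 (allylation), C6–C7 (crotylation), C8–C9 (Wittig, hydrogenation), C11–C12 (Julia–Kocienski, hydrogenation), C13–C5′ and C6′–ethyl (conjugate addition–allylation of 2-methylcyclohex-2-enone), C4′–CH3 (methyllithium), C1′=O (allylic oxidation).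
Forward order: the C1–C11 chain is built linearly from (S)-2-methylbutan-1-ol, the oxasilolane is closed in step 12 and opened by oxidation in step 13, the bought carbocycle is joined at C11=C12, and the 4-hydroxy-enone is made last.
Stereochemistry: C3 from (S)-2-methylbutan-1-ol, C4 and C6/C7 by iridium–SEGPHOS catalyst control, C10 from (R)-3-bromo-2-methylpropan-1-ol, C6′ by a copper–NHC catalyst, C5′ by alkylation anti to the C6′ ethyl, C4′ by axial methyl addition anti to the axial C5′ methyl.

Key step: step 12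

Remark on the chemistry: ligand antipodes are named for the sense of induction assumed here ((R)-SEGPHOS adding to the Re face of the aldehydes in steps 1 and 4, and the NHC antipode in step 18 that leads to 3S in 30); should a sense prove reversed, the mirror-image ligand is used and nothing else changes.

**Route**

Step 1
Reactants: 1 (S)-2-methylbutan-1-ol; 2 allyl acetate
Product: 4 (4R,5S)-5-methylhept-1-en-4-ol, via (S)-2-methylbutanal 3 (not isolated)
Conditions: allyl acetate (2 equiv), [Ir(cod)Cl]2 (2.5 mol%), (R)-SEGPHOS (5 mol%), 4-chloro-3-nitrobenzoic acid (10 mol%), Cs2CO3 (20 mol%), THF, 100 °C, sealed tube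
Reagents that add atoms: allyl acetate 2, C=CCOC(C)=O
Why: Iridium-catalysed transfer-hydrogenative carbonyl allylation from the alcohol oxidation level: the cyclometalated iridium π-allyl complex dehydrogenates 1 to aldehyde 3 and adds allyl to its Re face faster than the α-stereocenter can epimerise, so C4 (R) is set by the ligand (ethyl against methyl at C3 gives almost no substrate bias to overcome) and C3 is carried over from 1.

Step 2
Reactants: 4 (4R,5S)-5-methylhept-1-en-4-ol
Product: 5 (4R,5S)-4-(benzyloxy)-5-methylhept-1-ene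
Conditions: NaH, BnBr, Bu4NI (cat.), THF/DMF, 0 °C to rt
Reagents that add atoms: benzyl bromide, BrCc1ccccc1
Why: Williamson ether synthesis on the sodium alkoxide of the hindered secondary alcohol masks O4 with a group that is removed in step 10 together with the C8=C9 hydrogenation.

Step 3
Reactants: 5 (4R,5S)-4-(benzyloxy)-5-methylhept-1-ene
Product: 7 (3R,4S)-3-(benzyloxy)-4-methylhexan-1-ol, via ozonide 6 (not isolated)
Conditions: O3, CH2Cl2, −78 °C; then NaBH4, MeOH, −78 °C to rt
Reagents that add atoms: ozone, [O-][O+]=O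
Why: Ozonolysis with reductive work-up: 1,3-dipolar cycloaddition and Criegee rearrangement give ozonide 6, which NaBH4 reduces to the C6 primary alcohol, the oxidation level that step 4 needs, with loss of the terminal carbon as methanol.

Step 4
Reactants: 7 (3R,4S)-3-(benzyloxy)-4-methylhexan-1-ol; 8 but-3-en-2-yl acetate (racemic)
Product: 10 (3R,4S,6R,7S)-6-(benzyloxy)-3,7-dimethylnon-1-en-4-ol, via aldehyde 9 (not isolated)
Conditions: but-3-en-2-yl acetate (2 equiv), [Ir(cod)Cl]2 (2.5 mol%), (R)-SEGPHOS (5 mol%), 4-cyano-3-nitrobenzoic acid (10 mol%), Cs2CO3 (20 mol%), THF/H2O, 90 °C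
Reagents that add atoms: but-3-en-2-yl acetate 8, C=CC(C)OC(C)=O
Why: Iridium-catalysed transfer-hydrogenative anti-crotylation from the alcohol oxidation level: the (E)-σ-crotyl iridium species adds through a closed chair transition state to the Re face of transient aldehyde 9, which sets C6 (S) by the ligand and the C7 methyl anti to the new hydroxyl, while the β-benzyloxy aldehyde never accumulates and so should not eliminate.

Step 5
Reactants: 10 (3R,4S,6R,7S)-6-(benzyloxy)-3,7-dimethylnon-1-en-4-ol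
Product: 11 (3R,4S,6R,7S)-6-(benzyloxy)-4-[(tert-butyldimethylsilyl)oxy]-3,7-dimethylnon-1-ene
Conditions: TBSOTf, 2,6-lutidine, CH2Cl2, −78 to 0 °C
Reagents that add atoms: tert-butyldimethylsilyl triflate, CC(C)(C)[Si](C)(C)OS(=O)(=O)C(F)(F)F
Why: Silyl ether formation with the silyl triflate, which is reactive enough for the secondary hydroxyl next to the C7 methyl branch, puts on O6 a group that has no Si–H bond and survives hydrogenation, iridium catalysis and basic peroxide.

Step 6
Reactants: 11 (3R,4S,6R,7S)-6-(benzyloxy)-4-[(tert-butyldimethylsilyl)oxy]-3,7-dimethylnon-1-ene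
Product: 13 (2S,3S,5R,6S)-5-(benzyloxy)-3-[(tert-butyldimethylsilyl)oxy]-2,6-dimethyloctanal, via ozonide 12 (not isolated)
Conditions: O3, CH2Cl2, −78 °C; then PPh3, −78 °C to rt
Reagents that add atoms: ozone, [O-][O+]=O
Why: Ozonolysis with phosphine reduction of ozonide 12 cuts the vinyl group to the C8 aldehyde under neutral conditions, so the α-methyl stereocenter at C7 should not epimerise if the aldehyde is used at once.

Step 7
Reactants: 14 (R)-3-bromo-2-methylpropan-1-ol
Product: 15 (R)-(3-bromo-2-methylpropoxy)(tert-butyl)dimethylsilane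
Conditions: TBSCl, imidazole, CH2Cl2, 0 °C to rt
Reagents that add atoms: tert-butyldimethylsilyl chloride, CC(C)(C)[Si](C)(C)Cl
Why: Silylation of the primary alcohol with imidazole as a mild base protects O11 without the oxetane closure that a strong base would cause in this 3-bromo alcohol.

Step 8
Reactants: 15 (R)-(3-bromo-2-methylpropoxy)(tert-butyl)dimethylsilane
Product: 16 [(R)-3-[(tert-butyldimethylsilyl)oxy]-2-methylpropyl]triphenylphosphonium bromide
Conditions: PPh3 (neat), 110 °C; trituration with Et2O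
Reagents that add atoms: triphenylphosphine, c1ccc(cc1)P(c1ccccc1)c1ccccc1
Why: SN2 quaternisation of triphenylphosphine by the β-branched primary bromide gives a Wittig salt of a well-used type, and the C10 stereocenter is not involved.

Step 9
Reactants: 13 (2S,3S,5R,6S)-5-(benzyloxy)-3-[(tert-butyldimethylsilyl)oxy]-2,6-dimethyloctanal; 16 [(R)-3-[(tert-butyldimethylsilyl)oxy]-2-methylpropyl]triphenylphosphonium bromide
Product: 18 (2S,3Z,5R,6S,8R,9S)-8-(benzyloxy)-1,6-bis[(tert-butyldimethylsilyl)oxy]-2,5,9-trimethylundec-3-ene, via phosphonium ylide 17 (not isolated)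
Conditions: 16, NaN(SiMe3)2, THF, −78 to 0 °C; then 13, −78 °C to rt
Reagents that add atoms: none
Why: Wittig olefination: the non-stabilised ylide 17 adds to aldehyde 13 at low temperature without epimerising C7 and forms the C8=C9 bond mainly as the (Z)-alkene, whose geometry does not matter because it is hydrogenated next.

Step 10
Reactants: 18 (2S,3Z,5R,6S,8R,9S)-8-(benzyloxy)-1,6-bis[(tert-butyldimethylsilyl)oxy]-2,5,9-trimethylundec-3-ene
Product: 19 (3S,4R,6S,7R,10S)-6,11-bis[(tert-butyldimethylsilyl)oxy]-3,7,10-trimethylundecan-4-ol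
Conditions: H2 (1 atm), Pd(OH)2/C, EtOAc/EtOH, rt
Reagents that add atoms: none
Why: Heterogeneous catalytic hydrogenation and hydrogenolysis in one operation saturates C8=C9 and cleaves the benzyl ether, which frees O4 alone and removes the only alkene before the iridium steps, the silyl ethers being stable in the neutral medium.

Step 11
Reactants: 19 (3S,4R,6S,7R,10S)-6,11-bis[(tert-butyldimethylsilyl)oxy]-3,7,10-trimethylundecan-4-ol; 20 diethylsilane
Product: 21 O4 diethyl(hydrido)silyl ether of 19
Conditions: Et2SiH2 (1.5 equiv), [Ir(cod)OMe]2 (0.1 mol%), THF, rt; volatiles removed under vacuum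
Reagents that add atoms: diethylsilane 20, CC[SiH2]CC
Why: Iridium-catalysed dehydrogenative O-silylation of the secondary alcohol with a dihydrosilane stops at the mono-alkoxy(hydrido)silane because the second Si–H bond is far less reactive, and it installs the tether for step 12.

Step 12
Reactants: 21 O4 diethyl(hydrido)silyl ether of 19
Product: 22 (4S,5R)-5-[(2S,3R,6S)-2,7-bis[(tert-butyldimethylsilyl)oxy]-3,6-dimethylheptyl]-2,2,4-triethyl-1,2-oxasilolane
Conditions: [Ir(cod)OMe]2 (1 mol%), 3,4,7,8-tetramethyl-1,10-phenanthroline (2.5 mol%), norbornene (1.2 equiv), THF, 120 °C, sealed tube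
Reagents that add atoms: none
Why: The Si–H bond of 21 adds oxidatively to the phenanthroline-ligated iridium centre and the hydride is passed to norbornene, leaving an iridium silyl that cleaves a C3a–H bond to give a six-membered iridacycle (Ir, Si, O4, C4, C3, C3a), from which C–Si reductive elimination releases 22 while the second hydrogen also ends on the acceptor. This is the known iridium-catalysed γ-C(sp3)–H silylation of (hydrido)silyl ethers of secondary alcohols, applied here to a β-branched carbinol. The five-membered 1,2-oxasilolane (O4, Si, C3a, C3, C4) closes by intramolecular C–Si bond formation at the γ-carbon as the metal leaves the six-membered metallacycle. No stereocenter is formed, and C3 and C4 keep their configuration because only a C–H bond of the methyl substituent on C3 is broken. The step needs site selectivity, which the catalyst's strong preference for primary over secondary and tertiary C–H bonds supplies against the γ-methylene C2 and the γ-methine C6, and which the preference for a five-membered ring supplies against the primary δ-C1–H bonds. The O6 and O11 silyl groups have no Si–H bond, so the C7 and C10 methyl groups cannot be reached, and after step 10 the substrate holds no alkene or carbonyl group that an iridium hydride could reduce.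

Step 13
Reactants: 22 (4S,5R)-5-[(2S,3R,6S)-2,7-bis[(tert-butyldimethylsilyl)oxy]-3,6-dimethylheptyl]-2,2,4-triethyl-1,2-oxasilolane
Product: 23 (2R,3R,5S,6R,9S)-5,10-bis[(tert-butyldimethylsilyl)oxy]-2-ethyl-6,9-dimethyldecane-1,3-diol
Conditions: H2O2 (30% aq.), KHCO3, THF/MeOH, 50 °C
Reagents that add atoms: hydrogen peroxide, OO
Why: Tamao–Fleming oxidation: hydroperoxide adds to the alkoxy-activated silicon of the oxasilolane, C3a migrates from silicon to oxygen and hydrolysis releases the C3a,C4 diol, while the tert-butyldimethylsilyl ethers, which are not activated in this way, should be kept.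

Step 14
Reactants: 23 (2R,3R,5S,6R,9S)-5,10-bis[(tert-butyldimethylsilyl)oxy]-2-ethyl-6,9-dimethyldecane-1,3-diol
Product: 24 (4R,5R)-4-[(2S,3R,6S)-2,7-bis[(tert-butyldimethylsilyl)oxy]-3,6-dimethylheptyl]-5-ethyl-2,2-dimethyl-1,3-dioxane
Conditions: Me2C(OMe)2, PPTS (cat.), CH2Cl2, rt
Reagents that add atoms: 2,2-dimethoxypropane, COC(C)(C)OC
Why: Acid-catalysed transacetalisation closes the six-membered acetonide over the 1,3-diol, and the mild pyridinium acid should leave the silyl ethers intact.

Step 15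
Reactants: 24 (4R,5R)-4-[(2S,3R,6S)-2,7-bis[(tert-butyldimethylsilyl)oxy]-3,6-dimethylheptyl]-5-ethyl-2,2-dimethyl-1,3-dioxane
Product: 25 (2S,5R,6S)-6-[(tert-butyldimethylsilyl)oxy]-7-[(4R,5R)-5-ethyl-2,2-dimethyl-1,3-dioxan-4-yl]-2,5-dimethylheptan-1-ol
Conditions: HF·pyridine, pyridine, THF, 0 °C to rt
Reagents that add atoms: none
Why: Fluoride-mediated desilylation with pyridine-buffered HF·pyridine is selective on steric grounds for the primary O11 silyl ether over the secondary, doubly flanked O6 silyl ether and should not open the acetonide.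

Step 16
Reactants: 25 (2S,5R,6S)-6-[(tert-butyldimethylsilyl)oxy]-7-[(4R,5R)-5-ethyl-2,2-dimethyl-1,3-dioxan-4-yl]-2,5-dimethylheptan-1-ol
Product: 26 5-{[(2S,5R,6S)-6-[(tert-butyldimethylsilyl)oxy]-7-[(4R,5R)-5-ethyl-2,2-dimethyl-1,3-dioxan-4-yl]-2,5-dimethylheptyl]sulfanyl}-1-phenyl-1H-tetrazole
Conditions: 1-phenyl-1H-tetrazole-5-thiol, PPh3, DIAD, THF, 0 °C to rt
Reagents that add atoms: 1-phenyl-1H-tetrazole-5-thiol, Sc1nnnn1-c1ccccc1
Why: Mitsunobu reaction: the primary alcohol is activated as its alkoxyphosphonium salt and displaced by the acidic tetrazole thiol in an SN2 reaction at C11, which leaves the C10 stereocenter untouched.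

Step 17
Reactants: 26 the sulfide of step 16
Product: 27 5-{[(2S,5R,6S)-6-[(tert-butyldimethylsilyl)oxy]-7-[(4R,5R)-5-ethyl-2,2-dimethyl-1,3-dioxan-4-yl]-2,5-dimethylheptyl]sulfonyl}-1-phenyl-1H-tetrazole
Conditions: (NH4)6Mo7O24·4H2O (10 mol%), H2O2 (30% aq.), EtOH, 0 °C to rt
Reagents that add atoms: hydrogen peroxide, OO
Why: Molybdate-catalysed oxidation of the sulfide with hydrogen peroxide gives the sulfone by way of the sulfoxide, and the molecule holds no other group that a peroxomolybdate oxidises.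

Step 18
Reactants: 28 2-methylcyclohex-2-en-1-one
Product: 30 (2R,3S)-3-ethyl-2-methyl-2-(prop-2-en-1-yl)cyclohexan-1-one, via magnesium enolate 29 (not isolated)
Conditions: EtMgBr, Cu(OTf)2 (3 mol%), chiral N-mesityl-N′-(hydroxyalkyl)imidazolinium hexafluorophosphate (NHC precursor, 4 mol%), Et2O, −30 to 0 °C; then allyl iodide, DMPU, −30 °C to rt
Reagents that add atoms: ethylmagnesium bromide, CC[Mg]Br; allyl iodide, C=CCI
Why: Copper-catalysed asymmetric conjugate addition of a Grignard reagent to an α-substituted cyclic enone followed by enolate alkylation: the chiral NHC–copper catalyst delivers ethyl to one face of C3 of 28 and so sets C6′ (3S in 30), and allyl iodide then attacks the tetrasubstituted magnesium enolate 29 anti to the adjacent ethyl group, which makes the C5′ quaternary center with the future C13 trans to ethyl.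

Step 19
Reactants: 30 (2R,3S)-3-ethyl-2-methyl-2-(prop-2-en-1-yl)cyclohexan-1-one
Product: 32 2-[(1R,2S)-2-ethyl-1-methyl-6-oxocyclohexyl]acetaldehyde, via ozonide 31 (not isolated)
Conditions: O3, CH2Cl2, −78 °C; then PPh3, −78 °C to rt
Reagents that add atoms: ozone, [O-][O+]=O
Why: Ozonolysis with phosphine reduction of ozonide 31 turns the allyl group into the C12 aldehyde and does not touch the saturated ketone.

Step 20
Reactants: 27 the sulfone of step 17; 32 2-[(1R,2S)-2-ethyl-1-methyl-6-oxocyclohexyl]acetaldehyde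
Product: 34 (2R,3S)-2-[(2E,4S,7R,8S)-8-[(tert-butyldimethylsilyl)oxy]-9-[(4R,5R)-5-ethyl-2,2-dimethyl-1,3-dioxan-4-yl]-4,7-dimethylnon-2-en-1-yl]-3-ethyl-2-methylcyclohexan-1-one, via potassium sulfonyl carbanion 33 (not isolated)
Conditions: 27, KN(SiMe3)2, DME, −60 °C; then 32, −60 °C to rt
Reagents that add atoms: none
Why: Julia–Kocienski olefination: carbanion 33 adds to the aldehyde of 32, which is far more electrophilic than the ketone beside the quaternary center, and Smiles rearrangement with loss of SO2 and the tetrazolate forms the C11=C12 alkene, mainly (E) but of no consequence for the next step.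

Step 21
Reactants: 34 the (E)-alkene of step 20
Product: 35 (2R,3S)-2-[(4R,7R,8S)-8-[(tert-butyldimethylsilyl)oxy]-9-[(4R,5R)-5-ethyl-2,2-dimethyl-1,3-dioxan-4-yl]-4,7-dimethylnonyl]-3-ethyl-2-methylcyclohexan-1-one
Conditions: H2 (1 atm), Pd/C, EtOAc, rt
Reagents that add atoms: none
Why: Heterogeneous catalytic hydrogenation saturates the unhindered disubstituted C11=C12 alkene much faster than it would reduce the hindered ketone, and no benzyl-type group is left to be lost.

Step 22
Reactants: 35 the saturated ketone of step 21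
Product: 37 (5S,6R)-6-[(4R,7R,8S)-8-[(tert-butyldimethylsilyl)oxy]-9-[(4R,5R)-5-ethyl-2,2-dimethyl-1,3-dioxan-4-yl]-4,7-dimethylnonyl]-5-ethyl-6-methylcyclohex-2-en-1-one, via lithium enolate 36 (not isolated)
Conditions: LiN(iPr)2, THF, −78 °C; then N-tert-butylbenzenesulfinimidoyl chloride, −78 °C
Reagents that add atoms: none
Why: Ketone dehydrogenation by enolate sulfinimidoylation and syn-elimination: LiN(iPr)2 can deprotonate only C3′ because C5′ is quaternary, and the α-sulfilimine formed from enolate 36 eliminates at −78 °C to the C2′=C3′ enone, which cannot aromatise.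

Step 23
Reactants: 37 the enone of step 22
Product: 38 (1R,5S,6R)-6-[(4R,7R,8S)-8-[(tert-butyldimethylsilyl)oxy]-9-[(4R,5R)-5-ethyl-2,2-dimethyl-1,3-dioxan-4-yl]-4,7-dimethylnonyl]-5-ethyl-1,6-dimethylcyclohex-2-en-1-ol
Conditions: MeLi, Et2O, −78 °C; then H2O
Reagents that add atoms: methyllithium, [Li]C
Why: 1,2-Addition of methyllithium to the enone: in the half-chair with the C6′ ethyl equatorial the C5′ methyl is axial and blocks its own face, while the other half-chair is shielded on both faces, so methyl should enter along the axial trajectory anti to the C5′ methyl and form C4′ with hydroxyl cis to the C5′ methyl and the C6′ ethyl.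

Step 24
Reactants: 38 the tertiary allylic alcohol of step 23
Product: 39 (4R,5R,6R)-5-[(4R,7R,8S)-8-[(tert-butyldimethylsilyl)oxy]-9-[(4R,5R)-5-ethyl-2,2-dimethyl-1,3-dioxan-4-yl]-4,7-dimethylnonyl]-6-ethyl-4-hydroxy-4,5-dimethylcyclohex-2-en-1-one
Conditions: Rh2(cap)4 (1 mol%, cap = caprolactamate), t-BuOOH (70% aq., 5 equiv), K2CO3 (0.5 equiv), CH2Cl2, rt
Reagents that add atoms: tert-butyl hydroperoxide, CC(C)(C)OO
Why: Allylic C–H oxidation by tert-butylperoxyl radicals generated at the dirhodium catalyst: C1′ is the only allylic carbon that bears hydrogen because C4′ is fully substituted, the allyl radical should be trapped at the less hindered C1′ end and the peroxide collapses to the C1′ ketone, which gives the 4-hydroxy-enone without touching the tertiary alcohol.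

Step 25
Reactants: 39 the protected 4-hydroxy-enone of step 24
Product: 40 (4R,5R,6R)-5-[(4R,7R,8S,10R,11R)-8,10-dihydroxy-11-(hydroxymethyl)-4,7-dimethyltridecyl]-6-ethyl-4-hydroxy-4,5-dimethylcyclohex-2-en-1-one (CNP0104178.2)
Conditions: HF (48% aq.), MeCN, 0 °C to rt
Reagents that add atoms: none
Why: Acidic global deprotection: aqueous HF cleaves the O6 silyl ether and hydrolyses the acetonide, while the tertiary C4′ hydroxyl should not ionise because its cation would be destabilised by the enone, and the mild acid should not enolise C6′.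

**Compound list**

1 | (S)-2-methylbutan-1-ol | CC[C@H](C)CO | starting material
2 | allyl acetate | C=CCOC(C)=O | starting material
3 | (S)-2-methylbutanal (not isolated) | CC[C@H](C)C=O | intermediate
4 | (4R,5S)-5-methylhept-1-en-4-ol | CC[C@H](C)[C@H](O)CC=C | intermediate
5 | (4R,5S)-4-(benzyloxy)-5-methylhept-1-ene | CC[C@H](C)[C@H](OCc1ccccc1)CC=C | intermediate
6 | 3-[(2R,3S)-2-(benzyloxy)-3-methylpentyl]-1,2,4-trioxolane, ozonide of 5 (not isolated) | CC[C@H](C)[C@H](OCc1ccccc1)CC1OCOO1 | intermediate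
7 | (3R,4S)-3-(benzyloxy)-4-methylhexan-1-ol | CC[C@H](C)[C@H](OCc1ccccc1)CCO | intermediate
8 | but-3-en-2-yl acetate (racemic) | C=CC(C)OC(C)=O | starting material
9 | (3R,4S)-3-(benzyloxy)-4-methylhexanal (not isolated) | CC[C@H](C)[C@H](OCc1ccccc1)CC=O | intermediate
10 | (3R,4S,6R,7S)-6-(benzyloxy)-3,7-dimethylnon-1-en-4-ol | CC[C@H](C)[C@H](OCc1ccccc1)C[C@H](O)[C@H](C)C=C | intermediate
11 | (3R,4S,6R,7S)-6-(benzyloxy)-4-[(tert-butyldimethylsilyl)oxy]-3,7-dimethylnon-1-ene | CC[C@H](C)[C@H](OCc1ccccc1)C[C@H](O[Si](C)(C)C(C)(C)C)[C@H](C)C=C | intermediate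
12 | ozonide of 11, 1,2,4-trioxolane at C8 (not isolated) | CC[C@H](C)[C@H](OCc1ccccc1)C[C@H](O[Si](C)(C)C(C)(C)C)[C@H](C)C1OCOO1 | intermediate
13 | (2S,3S,5R,6S)-5-(benzyloxy)-3-[(tert-butyldimethylsilyl)oxy]-2,6-dimethyloctanal | CC[C@H](C)[C@H](OCc1ccccc1)C[C@H](O[Si](C)(C)C(C)(C)C)[C@H](C)C=O | intermediate
14 | (R)-3-bromo-2-methylpropan-1-ol | OC[C@@H](C)CBr | starting material
15 | (R)-(3-bromo-2-methylpropoxy)(tert-butyl)dimethylsilane | BrC[C@H](C)CO[Si](C)(C)C(C)(C)C | intermediate
16 | [(R)-3-[(tert-butyldimethylsilyl)oxy]-2-methylpropyl]triphenylphosphonium bromide | C[C@@H](C[P+](c1ccccc1)(c1ccccc1)c1ccccc1)CO[Si](C)(C)C(C)(C)C.[Br-] | intermediate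
17 | phosphonium ylide of 16 (not isolated) | C[C@@H](C=P(c1ccccc1)(c1ccccc1)c1ccccc1)CO[Si](C)(C)C(C)(C)C | intermediate
18 | (2S,3Z,5R,6S,8R,9S)-8-(benzyloxy)-1,6-bis[(tert-butyldimethylsilyl)oxy]-2,5,9-trimethylundec-3-ene | CC[C@H](C)[C@H](OCc1ccccc1)C[C@H](O[Si](C)(C)C(C)(C)C)[C@H](C)/C=C\[C@H](C)CO[Si](C)(C)C(C)(C)C | intermediate
19 | (3S,4R,6S,7R,10S)-6,11-bis[(tert-butyldimethylsilyl)oxy]-3,7,10-trimethylundecan-4-ol | CC[C@H](C)[C@H](O)C[C@H](O[Si](C)(C)C(C)(C)C)[C@H](C)CC[C@H](C)CO[Si](C)(C)C(C)(C)C | intermediate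
20 | diethylsilane | CC[SiH2]CC | starting material
21 | O4 diethyl(hydrido)silyl ether of 19 (C1–C11 chain, O6 and O11 as tert-butyldimethylsilyl ethers) | CC[C@H](C)[C@H](O[SiH](CC)CC)C[C@H](O[Si](C)(C)C(C)(C)C)[C@H](C)CC[C@H](C)CO[Si](C)(C)C(C)(C)C | intermediate
22 | (4S,5R)-5-[(2S,3R,6S)-2,7-bis[(tert-butyldimethylsilyl)oxy]-3,6-dimethylheptyl]-2,2,4-triethyl-1,2-oxasilolane | CC[C@@H]1C[Si](CC)(CC)O[C@@H]1C[C@H](O[Si](C)(C)C(C)(C)C)[C@H](C)CC[C@H](C)CO[Si](C)(C)C(C)(C)C | intermediate
23 | (2R,3R,5S,6R,9S)-5,10-bis[(tert-butyldimethylsilyl)oxy]-2-ethyl-6,9-dimethyldecane-1,3-diol | CC[C@H](CO)[C@H](O)C[C@H](O[Si](C)(C)C(C)(C)C)[C@H](C)CC[C@H](C)CO[Si](C)(C)C(C)(C)C | intermediate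
24 | (4R,5R)-4-[(2S,3R,6S)-2,7-bis[(tert-butyldimethylsilyl)oxy]-3,6-dimethylheptyl]-5-ethyl-2,2-dimethyl-1,3-dioxane | CC[C@@H]1COC(C)(C)O[C@@H]1C[C@H](O[Si](C)(C)C(C)(C)C)[C@H](C)CC[C@H](C)CO[Si](C)(C)C(C)(C)C | intermediate
25 | (2S,5R,6S)-6-[(tert-butyldimethylsilyl)oxy]-7-[(4R,5R)-5-ethyl-2,2-dimethyl-1,3-dioxan-4-yl]-2,5-dimethylheptan-1-ol | CC[C@@H]1COC(C)(C)O[C@@H]1C[C@H](O[Si](C)(C)C(C)(C)C)[C@H](C)CC[C@H](C)CO | intermediate
26 | 1-phenyl-1H-tetrazol-5-yl sulfide of 25 (C11–S) | CC[C@@H]1COC(C)(C)O[C@@H]1C[C@H](O[Si](C)(C)C(C)(C)C)[C@H](C)CC[C@H](C)CSc1nnnn1-c1ccccc1 | intermediate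
27 | 1-phenyl-1H-tetrazol-5-yl sulfone of 25 (C11–SO2) | CC[C@@H]1COC(C)(C)O[C@@H]1C[C@H](O[Si](C)(C)C(C)(C)C)[C@H](C)CC[C@H](C)CS(=O)(=O)c1nnnn1-c1ccccc1 | intermediate
28 | 2-methylcyclohex-2-en-1-one | CC1=CCCCC1=O | starting material
29 | bromomagnesium (S)-3-ethyl-2-methylcyclohex-1-en-1-olate (not isolated) | CC1=C(O[Mg]Br)CCC[C@@H]1CC | intermediate
30 | (2R,3S)-3-ethyl-2-methyl-2-(prop-2-en-1-yl)cyclohexan-1-one | C=CC[C@]1(C)[C@@H](CC)CCCC1=O | intermediate
31 | ozonide of 30, 1,2,4-trioxolane at C12 (not isolated) | C1(C[C@]2(C)[C@@H](CC)CCCC2=O)OCOO1 | intermediate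
32 | 2-[(1R,2S)-2-ethyl-1-methyl-6-oxocyclohexyl]acetaldehyde | O=CC[C@]1(C)[C@@H](CC)CCCC1=O | intermediate
33 | potassium α-sulfonyl carbanion of 27 (not isolated) | CC[C@@H]1COC(C)(C)O[C@@H]1C[C@H](O[Si](C)(C)C(C)(C)C)[C@H](C)CC[C@H](C)[CH-]S(=O)(=O)c1nnnn1-c1ccccc1.[K+] | intermediate
34 | (2R,3S)-2-[(2E,4S,7R,8S)-8-[(tert-butyldimethylsilyl)oxy]-9-[(4R,5R)-5-ethyl-2,2-dimethyl-1,3-dioxan-4-yl]-4,7-dimethylnon-2-en-1-yl]-3-ethyl-2-methylcyclohexan-1-one | CC[C@@H]1COC(C)(C)O[C@@H]1C[C@H](O[Si](C)(C)C(C)(C)C)[C@H](C)CC[C@H](C)/C=C/C[C@]1(C)[C@@H](CC)CCCC1=O | intermediate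
35 | (2R,3S)-2-[(4R,7R,8S)-8-[(tert-butyldimethylsilyl)oxy]-9-[(4R,5R)-5-ethyl-2,2-dimethyl-1,3-dioxan-4-yl]-4,7-dimethylnonyl]-3-ethyl-2-methylcyclohexan-1-one | CC[C@@H]1COC(C)(C)O[C@@H]1C[C@H](O[Si](C)(C)C(C)(C)C)[C@H](C)CC[C@H](C)CCC[C@]1(C)[C@@H](CC)CCCC1=O | intermediate
36 | lithium enolate of 35, C3′=C4′–OLi (not isolated) | CC[C@@H]1COC(C)(C)O[C@@H]1C[C@H](O[Si](C)(C)C(C)(C)C)[C@H](C)CC[C@H](C)CCC[C@]1(C)[C@@H](CC)CCC=C1O[Li] | intermediate
37 | (5S,6R)-6-[(4R,7R,8S)-8-[(tert-butyldimethylsilyl)oxy]-9-[(4R,5R)-5-ethyl-2,2-dimethyl-1,3-dioxan-4-yl]-4,7-dimethylnonyl]-5-ethyl-6-methylcyclohex-2-en-1-one | CC[C@@H]1COC(C)(C)O[C@@H]1C[C@H](O[Si](C)(C)C(C)(C)C)[C@H](C)CC[C@H](C)CCC[C@]1(C)[C@@H](CC)CC=CC1=O | intermediate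
38 | (1R,5S,6R)-6-[(4R,7R,8S)-8-[(tert-butyldimethylsilyl)oxy]-9-[(4R,5R)-5-ethyl-2,2-dimethyl-1,3-dioxan-4-yl]-4,7-dimethylnonyl]-5-ethyl-1,6-dimethylcyclohex-2-en-1-ol | CC[C@@H]1COC(C)(C)O[C@@H]1C[C@H](O[Si](C)(C)C(C)(C)C)[C@H](C)CC[C@H](C)CCC[C@]1(C)[C@@H](CC)CC=C[C@@]1(C)O | intermediate
39 | (4R,5R,6R)-5-[(4R,7R,8S)-8-[(tert-butyldimethylsilyl)oxy]-9-[(4R,5R)-5-ethyl-2,2-dimethyl-1,3-dioxan-4-yl]-4,7-dimethylnonyl]-6-ethyl-4-hydroxy-4,5-dimethylcyclohex-2-en-1-one | CC[C@@H]1COC(C)(C)O[C@@H]1C[C@H](O[Si](C)(C)C(C)(C)C)[C@H](C)CC[C@H](C)CCC[C@]1(C)[C@@H](CC)C(=O)C=C[C@@]1(C)O | intermediate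
40 | (4R,5R,6R)-5-[(4R,7R,8S,10R,11R)-8,10-dihydroxy-11-(hydroxymethyl)-4,7-dimethyltridecyl]-6-ethyl-4-hydroxy-4,5-dimethylcyclohex-2-en-1-one (CNP0104178.2) | CC[C@H](CO)[C@H](O)C[C@H](O)[C@H](C)CC[C@H](C)CCC[C@]1(C)[C@@H](CC)C(=O)C=C[C@@]1(C)O | target

**Step count**

Total: 25 steps.
Longest linear sequence: 21 steps (steps 1–6, 9–17 and 20–25). Steps 7–8 and 18–19 are side branches.

**Steps most likely to fail**

Step 24. The allyl radical may be trapped at C3′ with migration of the double bond, and hydrogen abstraction at C1′ next to the branched C6′ may be slow enough for unselective oxidation to compete. The fallback sets out from 38 and uses a pericyclic path in place of the radical one. SeO2 (cat.) with t-BuOOH in CH2Cl2 at rt should react by an ene reaction that can take hydrogen only from C1′, and the following [2,3]-sigmatropic shift returns oxygen to C1′ to give the C1′ allylic alcohol F3 (both C1′ epimers serve). Dess–Martin periodinane with NaHCO3 in CH2Cl2 then oxidises the secondary allylic hydroxyl, not the tertiary one, and the route is rejoined at 39.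

Step 23. Facial selectivity of the carbonyl addition may be poor if attack syn to the C5′ methyl competes, and the basic reagent may deprotonate the γ-position of the enone. The fallback sets out from 37 and delivers the carbon as a methylene. Corey–Chaykovsky epoxidation with dimethylsulfonium methylide (Me3SI, n-BuLi, THF, −10 °C) adds irreversibly and with a stronger axial preference than alkyllithium reagents, and should give the spiro-oxirane F2 with its oxygen cis to the C5′ methyl. LiEt3BH in THF at 0 °C then opens the oxirane at its CH2 terminus, and the route is rejoined at 38.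

Step 18. C-allylation of the hindered tetrasubstituted magnesium enolate may be incomplete, with O-allylation, enolate equilibration and loss of the anti selectivity as competing processes. The fallback sets out from 28 and moves the C–C bond formation to palladium. After the same copper-catalysed ethyl addition, enolate 29 is quenched with allyl chloroformate to give the allyl enol carbonate F1. Pd2(dba)3 with PPh3 (or a chiral phosphinooxazoline that reinforces the substrate bias) in THF at rt then effects a decarboxylative Tsuji allylation through a zerovalent palladium catalyst, which forms the quaternary center regiospecifically anti to the ethyl group, and the route is rejoined at 30.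

**Further compounds**

F1 | step 18 | allyl (S)-3-ethyl-2-methylcyclohex-1-en-1-yl carbonate | CC1=C(OC(=O)OCC=C)CCC[C@@H]1CC
F2 | step 23 | spiro-oxirane at C4′ of 37 (oxirane oxygen cis to the C5′ methyl, C2′=C3′ retained) | CC[C@@H]1COC(C)(C)O[C@@H]1C[C@H](O[Si](C)(C)C(C)(C)C)[C@H](C)CC[C@H](C)CCC[C@]1(C)[C@@H](CC)CC=C[C@]12CO2
F3 | step 24 | C1′ allylic alcohol of 38 (mixture at C1′) | CC[C@@H]1COC(C)(C)O[C@@H]1C[C@H](O[Si](C)(C)C(C)(C)C)[C@H](C)CC[C@H](C)CCC[C@]1(C)[C@@H](CC)C(O)C=C[C@@]1(C)O
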